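Everything rests on cutting the oxazole at C2, across both C2–N3 and C2–O1. C2 is flanked by N3 and O1 and has pyrrole C2 as its only carbon neighbour, so it sits at the acid oxidation level and can arrive as a pyrrole-2-carbonyl chloride. The partner is an azidomethyl ketone on indole C3, which already carries O1, C5, C4 and N3 in sequence. A one-pot Staudinger/aza-Wittig condensation joins the two halves, forms both bonds to C2 and closes the oxazole ring without acid, oxidant or transition metal, so both C–Br bonds survive. Both ring nitrogens are tosylated in the precursors; one carbonate-mediated methanolysis then releases the target.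

Key step: step 7

Assumption: the target has no stereocentre. Compound 6 is taken as purchasable. Acid chloride 9 is freed from volatiles and used crude at once. Azido ketone 5 is kept cold, away from base and light, and is not stored.

Step 1
Reactants: 1 6-bromo-4-methoxy-1H-indole; 2 chloroacetyl chloride
Product: 3 1-(6-bromo-4-methoxy-1H-indol-3-yl)-2-chloroethanone
Conditions: Et2AlCl (1.5 equiv, hexane), CH2Cl2, 0 °C; then 2 (1.5 equiv), 0 °C
Reagents that add atoms: none
Why: Friedel–Crafts acylation of the unprotected indole at C3, its most nucleophilic (enamine-type) carbon, promoted by the mild Lewis acid Et2AlCl, which also consumes the HCl released, so that neither N-acylation nor cleavage of the C4 methyl ether is expected.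

Step 2
Reactants: 3 1-(6-bromo-4-methoxy-1H-indol-3-yl)-2-chloroethanone
Product: 4 1-(6-bromo-4-methoxy-1-tosylindol-3-yl)-2-chloroethanone
Conditions: TsCl (1.2 equiv), i-Pr2NEt (1.5 equiv), DMAP (0.1 equiv), CH2Cl2, 0 °C to rt
Reagents that add atoms: p-toluenesulfonyl chloride (TsCl), Cc1ccc(S(=O)(=O)Cl)cc1
Why: N-sulfonylation of the acidic N–H of a 3-acylindole (a vinylogous amide) under DMAP catalysis with a hindered amine base, conditions mild enough that the alpha-chloro ketone should be neither enolised nor displaced.

Step 3
Reactants: 4 1-(6-bromo-4-methoxy-1-tosylindol-3-yl)-2-chloroethanone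
Product: 5 2-azido-1-(6-bromo-4-methoxy-1-tosylindol-3-yl)ethanone
Conditions: NaN3 (1.3 equiv), acetone/H2O, rt
Reagents that add atoms: sodium azide (NaN3), [Na+].[N-]=[N+]=[N-]
Why: SN2 displacement of the carbonyl-activated primary chloride by azide, a fast substitution that needs no base and should leave the N-tosyl group and the aryl bromide alone.

Step 4
Reactants: 6 5-bromo-1H-pyrrole-2-carbaldehyde
Product: 7 5-bromo-1-tosylpyrrole-2-carbaldehyde
Conditions: NaH (1.2 equiv), THF, 0 °C; then TsCl (1.15 equiv), 0 °C to rt
Reagents that add atoms: p-toluenesulfonyl chloride (TsCl), Cc1ccc(S(=O)(=O)Cl)cc1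
Why: N-sulfonylation of the sodium pyrrolide, whose N–H is acidified by the 2-formyl group; the sulfonyl group also lowers the electron density of the bromopyrrole for the oxidation that follows.

Step 5
Reactants: 7 5-bromo-1-tosylpyrrole-2-carbaldehyde
Product: 8 5-bromo-1-tosylpyrrole-2-carboxylic acid
Conditions: NaClO2, NaH2PO4, 2-methyl-2-butene, t-BuOH/THF/H2O, 0 °C to rt
Reagents that add atoms: sodium chlorite (NaClO2), [Na+].[O-]Cl=O
Why: Pinnick oxidation of the aldehyde under buffered conditions, with 2-methyl-2-butene trapping HOCl so that the ring is not chlorinated; the aldehyde oxidation level is chosen because saponification of an ester would strip the N-tosyl group.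

Step 6
Reactants: 8 5-bromo-1-tosylpyrrole-2-carboxylic acid
Product: 9 5-bromo-1-tosylpyrrole-2-carbonyl chloride
Conditions: (COCl)2 (1.5 equiv), DMF (cat.), CH2Cl2, 0 °C to rt; evaporate with toluene
Reagents that add atoms: oxalyl chloride, O=C(Cl)C(=O)Cl
Why: Acid chloride formation through the catalytic chloroiminium species from DMF and oxalyl chloride, which leaves only gaseous by-products so that the crude chloride can be used directly.

Step 7
Reactants: 5 2-azido-1-(6-bromo-4-methoxy-1-tosylindol-3-yl)ethanone; 9 5-bromo-1-tosylpyrrole-2-carbonyl chloride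
Product: 12 5-(6-bromo-4-methoxy-1-tosylindol-3-yl)-2-(5-bromo-1-tosylpyrrol-2-yl)oxazole, via iminophosphorane 10 (not isolated), via imidoyl chloride 11 (not isolated)
Conditions: 5 + 9 (1.3 equiv), toluene, 0 °C; PPh3 (1.1 equiv) added last, 0 °C to rt; then Et3N (2.5 equiv), 70 °C
Reagents that add atoms: none
Why: PPh3 converts the azide of 5 into iminophosphorane 10 with loss of N2 (Staudinger reaction); the strongly nucleophilic phosphazene nitrogen is acylated by 9 and triphenylphosphine oxide departs with the acyl oxygen, leaving imidoyl chloride 11 (aza-Wittig-type condensation with an acyl chloride). Et3N then deprotonates the CH2 group between the imine nitrogen and the ketone, and the resulting species, drawn either as an enolate or, after chloride loss, as a carbonyl-conjugated nitrile ylide, ring-closes by 1,5-dipolar electrocyclisation; counted from the ketone oxygen this is a 5-endo closure onto C2, and loss of HCl gives the aromatic oxazole. The closest known reaction type is the one-pot conversion of alpha-azido ketones and acyl chlorides into 2,5-disubstituted oxazoles, which has been used for 5-(indol-3-yl)oxazoles. No stereocentre is formed. The step needs N-acylation of 10 to outrun its condensation with the ketone of a second molecule (pyrazine formation) and any acylation at ring nitrogen; the first is secured by generating 10 in the presence of excess 9, the second by the tosyl groups on both ring nitrogens, and the neutral to mildly basic, non-oxidising, metal-free medium should leave both C–Br bonds and the bromopyrrole intact.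

Step 8
Reactants: 12 5-(6-bromo-4-methoxy-1-tosylindol-3-yl)-2-(5-bromo-1-tosylpyrrol-2-yl)oxazole
Product: 13 5-(6-bromo-4-methoxy-1H-indol-3-yl)-2-(5-bromo-1H-pyrrol-2-yl)oxazole
Conditions: Cs2CO3 (6 equiv), THF/MeOH (2:1), rt to 45 °C; aq. NH4Cl
Reagents that add atoms: none
Why: Nucleophilic desulfonylation, in which methoxide generated by Cs2CO3 attacks the sulfonyl sulfur of both electron-poor N-tosyl azoles and releases the indole and pyrrole N–H under conditions that should not touch the aryl bromides, the methyl ether or the oxazole.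

Compound list
1 | 6-bromo-4-methoxy-1H-indole | COc1cc(Br)cc2[nH]ccc12 | starting material
2 | chloroacetyl chloride | O=C(Cl)CCl | starting material
3 | 1-(6-bromo-4-methoxy-1H-indol-3-yl)-2-chloroethanone | COc1cc(Br)cc2[nH]cc(C(=O)CCl)c12 | intermediate
4 | 1-(6-bromo-4-methoxy-1-tosylindol-3-yl)-2-chloroethanone | COc1cc(Br)cc2n(S(=O)(=O)c3ccc(C)cc3)cc(C(=O)CCl)c12 | intermediate
5 | 2-azido-1-(6-bromo-4-methoxy-1-tosylindol-3-yl)ethanone | COc1cc(Br)cc2n(S(=O)(=O)c3ccc(C)cc3)cc(C(=O)CN=[N+]=[N-])c12 | intermediate
6 | 5-bromo-1H-pyrrole-2-carbaldehyde | O=Cc1ccc(Br)[nH]1 | starting material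
7 | 5-bromo-1-tosylpyrrole-2-carbaldehyde | O=Cc1ccc(Br)n1S(=O)(=O)c1ccc(C)cc1 | intermediate
8 | 5-bromo-1-tosylpyrrole-2-carboxylic acid | O=C(O)c1ccc(Br)n1S(=O)(=O)c1ccc(C)cc1 | intermediate
9 | 5-bromo-1-tosylpyrrole-2-carbonyl chloride | O=C(Cl)c1ccc(Br)n1S(=O)(=O)c1ccc(C)cc1 | intermediate
10 | 1-(6-bromo-4-methoxy-1-tosylindol-3-yl)-2-[(triphenylphosphoranylidene)amino]ethanone (iminophosphorane) | COc1cc(Br)cc2n(S(=O)(=O)c3ccc(C)cc3)cc(C(=O)CN=P(c3ccccc3)(c3ccccc3)c3ccccc3)c12 | intermediate
11 | N-[2-(6-bromo-4-methoxy-1-tosylindol-3-yl)-2-oxoethyl]-5-bromo-1-tosylpyrrole-2-carboximidoyl chloride | COc1cc(Br)cc2n(S(=O)(=O)c3ccc(C)cc3)cc(C(=O)CN=C(Cl)c3ccc(Br)n3S(=O)(=O)c3ccc(C)cc3)c12 | intermediate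
12 | 5-(6-bromo-4-methoxy-1-tosylindol-3-yl)-2-(5-bromo-1-tosylpyrrol-2-yl)oxazole | COc1cc(Br)cc2n(S(=O)(=O)c3ccc(C)cc3)cc(-c3cnc(-c4ccc(Br)n4S(=O)(=O)c4ccc(C)cc4)o3)c12 | intermediate
13 | 5-(6-bromo-4-methoxy-1H-indol-3-yl)-2-(5-bromo-1H-pyrrol-2-yl)oxazole | COc1cc(Br)cc2[nH]cc(-c3cnc(-c4ccc(Br)[nH]4)o3)c12 | target

Total step count: 8. Longest linear sequence: 5 steps (steps 1, 2, 3, 7, 8; the pyrrole branch, steps 4, 5, 6, 7, 8, is equally long).

Steps most likely to fail

Step 7. The iminophosphorane may condense with the ketone of a second molecule (dihydropyrazine and pyrazine formation) faster than it is acylated, or the imidoyl chloride may be hydrolysed to the open amide instead of cyclising. The fallback sets out from 5 and 9 and comes back at 12, building the oxazole in stages. Staudinger reduction of 5 with PPh3 in wet THF in the presence of TsOH·H2O should trap the amine as 2-amino-1-(6-bromo-4-methoxy-1-tosylindol-3-yl)ethanone 4-methylbenzenesulfonate salt F1, protonation preventing self-condensation. Acylation with 9 (i-Pr2NEt, CH2Cl2, 0 °C) should give N-[2-(6-bromo-4-methoxy-1-tosylindol-3-yl)-2-oxoethyl]-5-bromo-1-tosylpyrrole-2-carboxamide F2. Robinson–Gabriel cyclodehydration under mild phosphine conditions (PPh3, iodine, Et3N, CH2Cl2) should then close the oxazole to 12.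

Step 1. Acylation may take place at nitrogen or on the methoxy-activated benzene ring instead of C3, or the Lewis acid may cleave the methyl ether that lies peri to the new ketone. The fallback sets out from 1 and comes back at 3, using a Vilsmeier–Haack acylation without Lewis acid or free acyl chloride. 2-Chloro-N,N-dimethylacetamide and POCl3 (1,2-dichloroethane, 0 °C to 50 °C) should attack C3 to give N-[1-(6-bromo-4-methoxy-1H-indol-3-yl)-2-chloroethylidene]-N-methylmethanaminium chloride F3. Hydrolysis of F3 with cold aqueous NaOAc should give 3.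

Step 2. The alpha-chloro ketone may alkylate the amine base, the DMAP catalyst or the indole nitrogen of a second molecule (oligomerisation) before sulfonylation is complete. The fallback sets out from 1 and comes back at 4, placing the tosyl group before the chloro ketone exists and reversing the polarity at C3. Iodination of 1 (iodine, KOH, DMF) should give 6-bromo-3-iodo-4-methoxy-1H-indole F4, which is tosylated at once (NaH, TsCl, THF) to 6-bromo-3-iodo-4-methoxy-1-tosylindole F5. Iodine–magnesium exchange with i-PrMgCl·LiCl (THF, −40 °C), much faster at the C3 iodide than at the C6 bromide, should give (6-bromo-4-methoxy-1-tosylindol-3-yl)magnesium chloride F6. Its Weinreb ketone synthesis with 2-chloro-N-methoxy-N-methylacetamide should deliver 4.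

Further compounds
F1 | step 7 | 2-amino-1-(6-bromo-4-methoxy-1-tosylindol-3-yl)ethanone 4-methylbenzenesulfonate salt | COc1cc(Br)cc2n(S(=O)(=O)c3ccc(C)cc3)cc(C(=O)C[NH3+])c12.Cc1ccc(S(=O)(=O)[O-])cc1
F2 | step 7 | N-[2-(6-bromo-4-methoxy-1-tosylindol-3-yl)-2-oxoethyl]-5-bromo-1-tosylpyrrole-2-carboxamide | COc1cc(Br)cc2n(S(=O)(=O)c3ccc(C)cc3)cc(C(=O)CNC(=O)c3ccc(Br)n3S(=O)(=O)c3ccc(C)cc3)c12
F3 | step 1 | N-[1-(6-bromo-4-methoxy-1H-indol-3-yl)-2-chloroethylidene]-N-methylmethanaminium chloride | COc1cc(Br)cc2[nH]cc(C(CCl)=[N+](C)C)c12.[Cl-]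
F4 | step 2 | 6-bromo-3-iodo-4-methoxy-1H-indole | COc1cc(Br)cc2[nH]cc(I)c12
F5 | step 2 | 6-bromo-3-iodo-4-methoxy-1-tosylindole | COc1cc(Br)cc2n(S(=O)(=O)c3ccc(C)cc3)cc(I)c12
F6 | step 2 | (6-bromo-4-methoxy-1-tosylindol-3-yl)magnesium chloride | COc1cc(Br)cc2n(S(=O)(=O)c3ccc(C)cc3)cc([Mg]Cl)c12
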